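**Plan**

- Retrosynthetic cuts, in order: the five O–benzyl bonds; the flavanone C2–aryl bond (ring F, conjugate arylation of a chromone); chromone ring E, traced back to an ortho-hydroxyacetophenone whose acetyl group enters ring D through an aryl iodide; the lactol C2–OH; then, together, the isoflavan C3–C4 and O1–C2 bonds; last the C4–ring A bond (aryllithium plus aldehyde).
- Enabling feature: isoflavan C4 is benzylic to ring A, lies ortho to the ring oxygen O1 and carries the 2,4,6-trioxygenated ring D. The array O1–C8a–C4a–C4 is therefore a masked ortho-quinone methide that lacks only C2 and the ring B-bearing C3 of pyran ring C.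
- Forward order: rings A and D are joined at C4 and stored as a sulfone; ring C is closed by aminocatalysed annulation with the ring B acetaldehyde and the lactol is reduced; ring D is deallylated, acetylated through its iodide and annulated to chromone ring E; ring F is added last, before global hydrogenolysis.
- Stereochemistry: C3 (R) comes from the enamine of an (R)-diarylprolinol silyl ether and C4 (S) is set trans to it in the same step; flavanone C2 (S) comes from a chiral diphosphine–rhodium catalyst, independent of the remote centres.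

Key step: step 9

Assumption: the sense of induction is assigned by analogy (the (R)-prolinol ether for 3R as in enamine additions to nitroalkenes, the (S)-biaryl diphosphine for 2S as in the rhodium-catalysed arylation of cyclohexenone); the antipodal catalyst is used if a model run shows the opposite sense.

Abbreviation used in names: Chr = (3R,4S)-7-(benzyloxy)-3-[3-(benzyloxy)-2,4-dimethoxyphenyl]chroman-4-yl.

**Route**

Step 1
Reactants: 1 2,6-dimethoxyphenol
Product: 2 2-(benzyloxy)-1,3-dimethoxybenzene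
Conditions: BnBr, K2CO3, DMF, 60 °C
Reagents that add atoms: benzyl bromide, BrCc1ccccc1
Why: Williamson ether synthesis on the acidic, flanked phenol; benzyl is chosen so that this oxygen is freed with all the others in the final hydrogenolysis.

Step 2
Reactants: 2 2-(benzyloxy)-1,3-dimethoxybenzene
Product: 4 3-(benzyloxy)-2,4-dimethoxybenzaldehyde, via aryl iminium chloride 3 (not isolated)
Conditions: POCl3, DMF, 0 → 75 °C; then ice-water
Reagents that add atoms: N,N-dimethylformamide, CN(C)C=O; water, O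
Why: Vilsmeier–Haack formylation; as in 1,2,3-trimethoxybenzene the chloroiminium ion should attack C4, ortho and para to the two coplanar methoxy groups, because the central benzyloxy group is twisted out of conjugation and directs weakly.

Step 3
Reactants: 4 3-(benzyloxy)-2,4-dimethoxybenzaldehyde
Product: 6 2-[3-(benzyloxy)-2,4-dimethoxyphenyl]acetaldehyde, via methyl enol ether 5 (not isolated)
Conditions: (MeOCH2)PPh3Cl, KOt-Bu, THF, 0 °C; then 2 M HCl, THF, rt
Reagents that add atoms: (methoxymethyl)triphenylphosphonium chloride, COC[P+](c1ccccc1)(c1ccccc1)c1ccccc1.[Cl-]; water, O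
Why: Wittig methoxymethylenation followed by acid hydrolysis of the enol ether is the standard one-carbon homologation of an aryl aldehyde to an arylacetaldehyde; 6 is sensitive to air and base and should be used soon after a short filtration.

Step 4
Reactants: 7 2,4,6-trihydroxybenzaldehyde
Product: 8 4-(allyloxy)-2,6-dihydroxybenzaldehyde
Conditions: allyl bromide (1.0 equiv), NaHCO3 (1.1 equiv), DMF, rt
Reagents that add atoms: allyl bromide, C=CCBr
Why: Regioselective Williamson etherification: the 4-hydroxyl is the most acidic and the only one neither hydrogen-bonded to nor flanked by the formyl group, so one equivalent of allyl bromide with a weak base should alkylate it preferentially, and ortho-allylated or diallylated by-products are separable.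

Step 5
Reactants: 8 4-(allyloxy)-2,6-dihydroxybenzaldehyde
Product: 9 4-(allyloxy)-2,6-bis(benzyloxy)benzaldehyde
Conditions: BnBr (2.5 equiv), K2CO3, DMF, 60 °C
Reagents that add atoms: benzyl bromide, BrCc1ccccc1
Why: Williamson etherification under more forcing conditions alkylates the two chelated ortho hydroxyls, leaving the oxygen para to the formyl group as the only one with the orthogonal allyl group.

Step 6
Reactants: 10 4-bromoresorcinol
Product: 11 5-(benzyloxy)-2-bromophenol
Conditions: BnBr (1.0 equiv), K2CO3 (1.0 equiv), acetone, rt → 50 °C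
Reagents that add atoms: benzyl bromide, BrCc1ccccc1
Why: Regioselective Williamson mono-etherification: the hydroxyl para to bromine is less hindered and its phenoxide more nucleophilic than that of the ortho hydroxyl, which is hydrogen-bonded to bromine, so the 5-benzyl ether should predominate and be separated from its regioisomer and the dibenzyl ether.

Step 7
Reactants: 11 5-(benzyloxy)-2-bromophenol; 9 4-(allyloxy)-2,6-bis(benzyloxy)benzaldehyde
Product: 13 rac-5-(benzyloxy)-2-{[4-(allyloxy)-2,6-bis(benzyloxy)phenyl](hydroxy)methyl}phenol, via dilithio phenoxide 12 (not isolated)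
Conditions: n-BuLi (2.1 equiv), THF, −78 → 0 °C; then 9, −78 → 0 °C; then H2O
Reagents that add atoms: none
Why: Deprotonation and bromine–lithium exchange give the ortho-lithiated lithium phenoxide, whose 1,2-addition to the non-enolisable aldehyde forms the future C4–C4a bond; the carbinol centre is racemic but becomes planar in step 9, and the acid-sensitive diol is taken on after a neutral work-up.

Step 8
Reactants: 13 rac-5-(benzyloxy)-2-{[4-(allyloxy)-2,6-bis(benzyloxy)phenyl](hydroxy)methyl}phenol
Product: 14 rac-5-(benzyloxy)-2-{[4-(allyloxy)-2,6-bis(benzyloxy)phenyl](4-methylphenylsulfonyl)methyl}phenol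
Conditions: p-TolSO2H (1.5 equiv), CH2Cl2, rt
Reagents that add atoms: p-toluenesulfinic acid, Cc1ccc(cc1)S(=O)O
Why: Acid-promoted SN1 substitution: the sulfinic acid ionises the doubly donor-stabilised benzhydrol and the sulfinate is captured at sulfur, giving a crystallisable sulfone, the customary storable precursor of an ortho-quinone methide.

Step 9
Reactants: 14 rac-5-(benzyloxy)-2-{[4-(allyloxy)-2,6-bis(benzyloxy)phenyl](4-methylphenylsulfonyl)methyl}phenol; 6 2-[3-(benzyloxy)-2,4-dimethoxyphenyl]acetaldehyde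
Product: 16 (3R,4S)-4-[4-(allyloxy)-2,6-bis(benzyloxy)phenyl]-7-(benzyloxy)-3-[3-(benzyloxy)-2,4-dimethoxyphenyl]chroman-2-ol (both C2 anomers), via ortho-quinone methide 15 (not isolated)
Conditions: (R)-α,α-diphenylprolinol trimethylsilyl ether (20 mol %), NaHCO3 (2 equiv), CH2Cl2, 0 °C → rt
Reagents that add atoms: none
Why: NaHCO3 eliminates p-toluenesulfinate from 14 to give methide 15, while 6 condenses with the secondary amine to an E-enamine whose nucleophilic carbon adds to the exocyclic methide carbon (C3–C4 bond) with rearomatisation of ring A; hydrolysis of the iminium ion returns the catalyst and the phenol adds to the liberated aldehyde (O1–C2 bond). The closest known reaction is the diarylprolinol silyl ether-catalysed Michael addition/hemiacetalisation of aldehydes with ortho-quinone methides released from 2-(arylsulfonylmethyl)phenols, a stepwise formal [4+2] annulation. Pyran ring C closes by reversible 6-exo-trig hemiacetalisation, so C2 is obtained as an anomeric mixture that is of no consequence. C3 is controlled by the catalyst, whose diphenyl(silyloxy)methyl group blocks one face of the enamine, and C4 is set relative to C3 in the open Michael transition state, which should hold ring D and ring B apart and lead to the 3,4-trans lactol. The step needs C-alkylation at the methide carbon to outrun methide dimerisation and self-aldolisation of 6: the three ether oxygens of ring D stabilise and shield the methide, the heterogeneous base releases it slowly, and rearomatisation drives the addition. Kinetic diastereoselectivity must be high, because epimerisation of a cis adduct at the acidic C3 would lead into the enantiomeric trans series.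

Step 10
Reactants: 16 (3R,4S)-4-[4-(allyloxy)-2,6-bis(benzyloxy)phenyl]-7-(benzyloxy)-3-[3-(benzyloxy)-2,4-dimethoxyphenyl]chroman-2-ol
Product: 17 (3R,4S)-4-[4-(allyloxy)-2,6-bis(benzyloxy)phenyl]-7-(benzyloxy)-3-[3-(benzyloxy)-2,4-dimethoxyphenyl]chroman
Conditions: Et3SiH, BF3·OEt2, CH2Cl2, −78 → −40 °C
Reagents that add atoms: none
Why: Ionic hydrogenation: BF3·OEt2 ionises either anomer to the aryloxy-stabilised oxocarbenium ion, which Et3SiH reduces at C2 without touching C3 or C4; the low temperature is meant to spare the benzyl ethers and the acid-sensitive C4–ring D bond.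

Step 11
Reactants: 17 (3R,4S)-4-[4-(allyloxy)-2,6-bis(benzyloxy)phenyl]-7-(benzyloxy)-3-[3-(benzyloxy)-2,4-dimethoxyphenyl]chroman
Product: 18 3,5-bis(benzyloxy)-4-Chr-phenol
Conditions: Pd(PPh3)4 (5 mol %), morpholine, THF, rt
Reagents that add atoms: none
Why: Tsuji–Trost deallylation: zerovalent palladium ionises the aryl allyl ether to a π-allyl complex that morpholine intercepts, leaving benzyl and methyl ethers untouched and freeing only the ring D oxygen para to C4.

Step 12
Reactants: 18 3,5-bis(benzyloxy)-4-Chr-phenol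
Product: 19 3,5-bis(benzyloxy)-2-iodo-4-Chr-phenol
Conditions: NIS (1.0 equiv), DMF, −20 → 0 °C, dark
Reagents that add atoms: N-iodosuccinimide, O=C1CCC(=O)N1I
Why: Electrophilic aromatic iodination: the free phenol reinforced by two meta benzyloxy groups makes the two equivalent ring D positions ortho to the hydroxyl far more nucleophilic than any site of rings A and B, so one equivalent of reagent at low temperature should give the mono-iodide.

Step 13
Reactants: 19 3,5-bis(benzyloxy)-2-iodo-4-Chr-phenol
Product: 21 1-[2,4-bis(benzyloxy)-6-hydroxy-3-Chr-phenyl]ethan-1-one, via ethyl enol ether 20 (not isolated)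
Conditions: tributyl(1-ethoxyvinyl)stannane (1.5 equiv), PdCl2(PPh3)2 (5 mol %), toluene, 100 °C; then 1 M HCl, THF, rt
Reagents that add atoms: tributyl(1-ethoxyvinyl)stannane, CCCC[Sn](CCCC)(CCCC)C(=C)OCC; water, O
Why: Migita–Kosugi–Stille coupling with the 1-ethoxyvinyl stannane as an acetyl anion equivalent, then mild hydrolysis of the enol ether, places the acetyl group between the free hydroxyl and a benzyloxy group without a Lewis acid that could cleave the C4–ring D bond by retro-Friedel–Crafts reaction.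

Step 14
Reactants: 21 1-[2,4-bis(benzyloxy)-6-hydroxy-3-Chr-phenyl]ethan-1-one
Product: 23 5,7-bis(benzyloxy)-6-Chr-4H-chromen-4-one, via enaminone 22 (not isolated)
Conditions: Me2NCH(OMe)2, toluene, 95 °C; then conc. HCl (cat.), CH2Cl2, 40 °C
Reagents that add atoms: N,N-dimethylformamide dimethyl acetal, COC(OC)N(C)C
Why: Condensation of the methyl ketone with the amide acetal gives the enaminone, and acid-promoted addition of the only free phenol with loss of dimethylamine (the standard enaminone route to chromones) closes ring E; the other oxygen flanking the acyl group is benzylated, so the ring can form only toward the oxygen para to C4, which fixes the 6-substitution pattern.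

Step 15
Reactants: 23 5,7-bis(benzyloxy)-6-Chr-4H-chromen-4-one; 24 4-(benzyloxy)phenylboronic acid
Product: 25 (2S)-5,7-bis(benzyloxy)-2-[4-(benzyloxy)phenyl]-6-Chr-chroman-4-one
Conditions: [Rh(OH)(cod)]2 (2.5 mol %), (S)-MeO-F12-BIPHEP [(S)-6,6'-dimethoxy-2,2'-bis{bis(3,4,5-trifluorophenyl)phosphino}biphenyl] (5.5 mol %), toluene/H2O, 30 °C
Reagents that add atoms: none
Why: Hayashi–Miyaura asymmetric 1,4-addition: the aryl–rhodium species (monovalent rhodium) formed by transmetalation inserts the chromone C2=C3 bond on the face dictated by the diphosphine and water protonates the rhodium enolate, so flavanone C2 is set under catalyst control far from the existing centres; the electron-poor ligand keeps the catalyst active without added base, so the flavanone should not ring-open.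

Step 16
Reactants: 25 (2S)-5,7-bis(benzyloxy)-2-[4-(benzyloxy)phenyl]-6-Chr-chroman-4-one
Product: 26 (2S)-5,7-dihydroxy-6-[(3R,4S)-7-hydroxy-3-(3-hydroxy-2,4-dimethoxyphenyl)chroman-4-yl]-2-(4-hydroxyphenyl)chroman-4-one
Conditions: H2 (1 atm), 10% Pd/C, EtOAc/MeOH, rt
Reagents that add atoms: none
Why: Catalytic hydrogenolysis of the five aryl benzyl ethers under neutral conditions avoids the acid- or base-mediated retro-oxa-Michael opening that would scramble flavanone C2; the reaction is to be stopped at full debenzylation, before the aryl ketone or the benzylic C2–O bond is attacked.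

**Compound list**

1 | 2,6-dimethoxyphenol | COc1cccc(OC)c1O | starting material
2 | 2-(benzyloxy)-1,3-dimethoxybenzene | COc1cccc(OC)c1OCc1ccccc1 | intermediate
3 | N-[3-(benzyloxy)-2,4-dimethoxybenzylidene]-N-methylmethanaminium chloride | C[N+](C)=Cc1ccc(OC)c(OCc2ccccc2)c1OC.[Cl-] | intermediate
4 | 3-(benzyloxy)-2,4-dimethoxybenzaldehyde | COc1ccc(C=O)c(OC)c1OCc1ccccc1 | intermediate
5 | 2-(benzyloxy)-1,3-dimethoxy-4-(2-methoxyethenyl)benzene (E/Z mixture) | COC=Cc1ccc(OC)c(OCc2ccccc2)c1OC | intermediate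
6 | 2-[3-(benzyloxy)-2,4-dimethoxyphenyl]acetaldehyde | COc1ccc(CC=O)c(OC)c1OCc1ccccc1 | intermediate
7 | 2,4,6-trihydroxybenzaldehyde | O=Cc1c(O)cc(O)cc1O | starting material
8 | 4-(allyloxy)-2,6-dihydroxybenzaldehyde | O=Cc1c(O)cc(OCC=C)cc1O | intermediate
9 | 4-(allyloxy)-2,6-bis(benzyloxy)benzaldehyde | O=Cc1c(OCc2ccccc2)cc(OCC=C)cc1OCc1ccccc1 | intermediate
10 | 4-bromoresorcinol | Oc1ccc(Br)c(O)c1 | starting material
11 | 5-(benzyloxy)-2-bromophenol | Oc1cc(OCc2ccccc2)ccc1Br | intermediate
12 | lithium 5-(benzyloxy)-2-lithiophenolate | [Li]Oc1cc(OCc2ccccc2)ccc1[Li] | intermediate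
13 | rac-5-(benzyloxy)-2-{[4-(allyloxy)-2,6-bis(benzyloxy)phenyl](hydroxy)methyl}phenol | OC(c1ccc(OCc2ccccc2)cc1O)c1c(OCc2ccccc2)cc(OCC=C)cc1OCc1ccccc1 | intermediate
14 | rac-5-(benzyloxy)-2-{[4-(allyloxy)-2,6-bis(benzyloxy)phenyl](4-methylphenylsulfonyl)methyl}phenol | Cc1ccc(cc1)S(=O)(=O)C(c1ccc(OCc2ccccc2)cc1O)c1c(OCc2ccccc2)cc(OCC=C)cc1OCc1ccccc1 | intermediate
15 | 6-{[4-(allyloxy)-2,6-bis(benzyloxy)phenyl]methylidene}-3-(benzyloxy)cyclohexa-2,4-dien-1-one | O=C1C=C(OCc2ccccc2)C=CC1=Cc1c(OCc2ccccc2)cc(OCC=C)cc1OCc1ccccc1 | intermediate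
16 | (3R,4S)-4-[4-(allyloxy)-2,6-bis(benzyloxy)phenyl]-7-(benzyloxy)-3-[3-(benzyloxy)-2,4-dimethoxyphenyl]chroman-2-ol (C2 anomers) | COc1ccc([C@@H]2C(O)Oc3cc(OCc4ccccc4)ccc3[C@H]2c2c(OCc3ccccc3)cc(OCC=C)cc2OCc2ccccc2)c(OC)c1OCc1ccccc1 | intermediate
17 | (3R,4S)-4-[4-(allyloxy)-2,6-bis(benzyloxy)phenyl]-7-(benzyloxy)-3-[3-(benzyloxy)-2,4-dimethoxyphenyl]chroman | COc1ccc([C@@H]2COc3cc(OCc4ccccc4)ccc3[C@H]2c2c(OCc3ccccc3)cc(OCC=C)cc2OCc2ccccc2)c(OC)c1OCc1ccccc1 | intermediate
18 | 3,5-bis(benzyloxy)-4-{(3R,4S)-7-(benzyloxy)-3-[3-(benzyloxy)-2,4-dimethoxyphenyl]chroman-4-yl}phenol | COc1ccc([C@@H]2COc3cc(OCc4ccccc4)ccc3[C@H]2c2c(OCc3ccccc3)cc(O)cc2OCc2ccccc2)c(OC)c1OCc1ccccc1 | intermediate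
19 | 3,5-bis(benzyloxy)-4-{(3R,4S)-7-(benzyloxy)-3-[3-(benzyloxy)-2,4-dimethoxyphenyl]chroman-4-yl}-2-iodophenol | COc1ccc([C@@H]2COc3cc(OCc4ccccc4)ccc3[C@H]2c2c(OCc3ccccc3)cc(O)c(I)c2OCc2ccccc2)c(OC)c1OCc1ccccc1 | intermediate
20 | 3,5-bis(benzyloxy)-4-{(3R,4S)-7-(benzyloxy)-3-[3-(benzyloxy)-2,4-dimethoxyphenyl]chroman-4-yl}-2-(1-ethoxyethenyl)phenol | COc1ccc([C@@H]2COc3cc(OCc4ccccc4)ccc3[C@H]2c2c(OCc3ccccc3)cc(O)c(C(=C)OCC)c2OCc2ccccc2)c(OC)c1OCc1ccccc1 | intermediate
21 | 1-[2,4-bis(benzyloxy)-3-{(3R,4S)-7-(benzyloxy)-3-[3-(benzyloxy)-2,4-dimethoxyphenyl]chroman-4-yl}-6-hydroxyphenyl]ethan-1-one | COc1ccc([C@@H]2COc3cc(OCc4ccccc4)ccc3[C@H]2c2c(OCc3ccccc3)cc(O)c(C(C)=O)c2OCc2ccccc2)c(OC)c1OCc1ccccc1 | intermediate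
22 | (E)-1-[2,4-bis(benzyloxy)-3-{(3R,4S)-7-(benzyloxy)-3-[3-(benzyloxy)-2,4-dimethoxyphenyl]chroman-4-yl}-6-hydroxyphenyl]-3-(dimethylamino)prop-2-en-1-one | COc1ccc([C@@H]2COc3cc(OCc4ccccc4)ccc3[C@H]2c2c(OCc3ccccc3)cc(O)c(C(=O)/C=C/N(C)C)c2OCc2ccccc2)c(OC)c1OCc1ccccc1 | intermediate
23 | 5,7-bis(benzyloxy)-6-{(3R,4S)-7-(benzyloxy)-3-[3-(benzyloxy)-2,4-dimethoxyphenyl]chroman-4-yl}-4H-chromen-4-one | COc1ccc([C@@H]2COc3cc(OCc4ccccc4)ccc3[C@H]2c2c(OCc3ccccc3)cc3occc(=O)c3c2OCc2ccccc2)c(OC)c1OCc1ccccc1 | intermediate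
24 | 4-(benzyloxy)phenylboronic acid | OB(O)c1ccc(OCc2ccccc2)cc1 | starting material
25 | (2S)-5,7-bis(benzyloxy)-2-[4-(benzyloxy)phenyl]-6-{(3R,4S)-7-(benzyloxy)-3-[3-(benzyloxy)-2,4-dimethoxyphenyl]chroman-4-yl}chroman-4-one | COc1ccc([C@@H]2COc3cc(OCc4ccccc4)ccc3[C@H]2c2c(OCc3ccccc3)cc3c(c2OCc2ccccc2)C(=O)C[C@@H](c2ccc(OCc4ccccc4)cc2)O3)c(OC)c1OCc1ccccc1 | intermediate
26 | (2S)-5,7-dihydroxy-6-[(3R,4S)-7-hydroxy-3-(3-hydroxy-2,4-dimethoxyphenyl)chroman-4-yl]-2-(4-hydroxyphenyl)chroman-4-one | COc1ccc([C@@H]2COc3cc(O)ccc3[C@H]2c2c(O)cc3c(c2O)C(=O)C[C@@H](c2ccc(O)cc2)O3)c(OC)c1O | target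

**Count and risks**

Total step count: 16. Longest linear sequence: 12 steps (steps 4, 5 and 7 to 16, from 7 to 26).

Steps most likely to fail:

1. Step 9. The hindered enamine may add too slowly to the strongly stabilised, crowded methide, so that self-aldolisation of 6 or methide dimerisation takes over, and facial or diastereofacial control may be poor. The fallback is auxiliary-controlled enolate addition to the same methide, so the same two bonds are formed. It sets out from 6 and uses 14 as before.
   - Pinnick oxidation (NaClO2, NaH2PO4, 2-methyl-2-butene, t-BuOH/H2O) should give 2-[3-(benzyloxy)-2,4-dimethoxyphenyl]acetic acid F1.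
   - Coupling with (R)-4-benzyloxazolidin-2-one (DCC, DMAP, CH2Cl2) should give (R)-4-benzyl-3-{2-[3-(benzyloxy)-2,4-dimethoxyphenyl]acetyl}oxazolidin-2-one F2.
   - Its sodium enolate (NaN(SiMe3)2, THF, −78 °C; two equivalents, the first releasing 15 from 14) should add to the methide anti to the benzyl group of the auxiliary, giving the Michael adduct F3.
   - On warming, the phenoxide of F3 should displace the auxiliary to give (3R,4S)-4-[4-(allyloxy)-2,6-bis(benzyloxy)phenyl]-7-(benzyloxy)-3-[3-(benzyloxy)-2,4-dimethoxyphenyl]chroman-2-one F4.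
   - Reduction of the lactone with i-Bu2AlH (CH2Cl2, −78 °C) would rejoin the route at lactol 16.

2. Step 12. Iodination may run on to the di-iodide, or attack the ring D carbon para to the hydroxyl with loss of the chromanyl cation or oxidation to a para-quinone methide, and the hindered iodide may then couple sluggishly in step 13. The fallback replaces halogenation and cross-coupling by chelation-controlled ortho-formylation. It sets out from 18.
   - MgCl2, Et3N and paraformaldehyde in MeCN at reflux should give 2,4-bis(benzyloxy)-3-Chr-6-hydroxybenzaldehyde F5.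
   - MeMgBr (THF, 0 °C) should then give 3,5-bis(benzyloxy)-4-Chr-2-(1-hydroxyethyl)phenol F6 as a mixture of carbinol epimers.
   - MnO2 (CH2Cl2, rt) should oxidise the benzylic alcohol, and the route is rejoined at acetophenone 21.

3. Step 15. The electron-rich, peri-substituted chromone may be arylated slowly, the rhodium enolate may open to a chalcone, or facial selectivity may be insufficient. The fallback forms flavanone C2 by C–O instead of C–C bond formation. It sets out from 21.
   - Claisen–Schmidt condensation with 4-(benzyloxy)benzaldehyde (KOH, EtOH/THF, rt) should give (E)-1-[2,4-bis(benzyloxy)-3-Chr-6-hydroxyphenyl]-3-[4-(benzyloxy)phenyl]prop-2-en-1-one F7.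
   - 6-endo-trig oxa-Michael cyclisation under a quinine-derived bifunctional thiourea (toluene, rt) should close ring E.
   - The C2 epimers are diastereomers, so the 2S isomer can be separated and the 2R isomer returned to F7 by base equilibration; the route is rejoined at 25.

**Further compounds**

F1 | step 9 | 2-[3-(benzyloxy)-2,4-dimethoxyphenyl]acetic acid | COc1ccc(CC(=O)O)c(OC)c1OCc1ccccc1
F2 | step 9 | (R)-4-benzyl-3-{2-[3-(benzyloxy)-2,4-dimethoxyphenyl]acetyl}oxazolidin-2-one | COc1ccc(CC(=O)N2[C@H](Cc3ccccc3)COC2=O)c(OC)c1OCc1ccccc1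
F3 | step 9 | (R)-3-{(2R,3S)-3-[4-(allyloxy)-2,6-bis(benzyloxy)phenyl]-3-[4-(benzyloxy)-2-hydroxyphenyl]-2-[3-(benzyloxy)-2,4-dimethoxyphenyl]propanoyl}-4-benzyloxazolidin-2-one | COc1ccc([C@H](C(=O)N2[C@H](Cc3ccccc3)COC2=O)[C@@H](c2ccc(OCc3ccccc3)cc2O)c2c(OCc3ccccc3)cc(OCC=C)cc2OCc2ccccc2)c(OC)c1OCc1ccccc1
F4 | step 9 | (3R,4S)-4-[4-(allyloxy)-2,6-bis(benzyloxy)phenyl]-7-(benzyloxy)-3-[3-(benzyloxy)-2,4-dimethoxyphenyl]chroman-2-one | COc1ccc([C@@H]2C(=O)Oc3cc(OCc4ccccc4)ccc3[C@H]2c2c(OCc3ccccc3)cc(OCC=C)cc2OCc2ccccc2)c(OC)c1OCc1ccccc1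
F5 | step 12 | 2,4-bis(benzyloxy)-3-{(3R,4S)-7-(benzyloxy)-3-[3-(benzyloxy)-2,4-dimethoxyphenyl]chroman-4-yl}-6-hydroxybenzaldehyde | COc1ccc([C@@H]2COc3cc(OCc4ccccc4)ccc3[C@H]2c2c(OCc3ccccc3)cc(O)c(C=O)c2OCc2ccccc2)c(OC)c1OCc1ccccc1
F6 | step 12 | 3,5-bis(benzyloxy)-4-{(3R,4S)-7-(benzyloxy)-3-[3-(benzyloxy)-2,4-dimethoxyphenyl]chroman-4-yl}-2-(1-hydroxyethyl)phenol (carbinol epimers) | COc1ccc([C@@H]2COc3cc(OCc4ccccc4)ccc3[C@H]2c2c(OCc3ccccc3)cc(O)c(C(C)O)c2OCc2ccccc2)c(OC)c1OCc1ccccc1
F7 | step 15 | (E)-1-[2,4-bis(benzyloxy)-3-{(3R,4S)-7-(benzyloxy)-3-[3-(benzyloxy)-2,4-dimethoxyphenyl]chroman-4-yl}-6-hydroxyphenyl]-3-[4-(benzyloxy)phenyl]prop-2-en-1-one | COc1ccc([C@@H]2COc3cc(OCc4ccccc4)ccc3[C@H]2c2c(OCc3ccccc3)cc(O)c(C(=O)/C=C/c3ccc(OCc4ccccc4)cc3)c2OCc2ccccc2)c(OC)c1OCc1ccccc1
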